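**Plan**

- Retrosynthetic cuts: the side-chain ester C–O; the C1/C4 quinone carbonyls back to two dimethyl ketals; ring A at C8–C8a (6π electrocyclization after 4π opening of a cyclobutenone); C5–C4a (vinyllithium + cyclobutenedione); C6–C1′ (α-oxy organolithium + vinylogous ester).
- Forward order: ring B enters preformed at the quinone oxidation level as bromo-p-benzoquinone bis(dimethyl ketal); C5–C8 come from diisopropyl squarate; the C6 side chain is attached by 1,2-addition and carbonyl transposition; ring A closes last by thermal ring expansion; ketal hydrolysis and esterification finish.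
- Enabling feature: ring A (C4a, C5–C8, C8a) is a para-hydroquinone mono-methyl ether with C5–OMe beside the C6 chain and C8–OH beside C7–H. This is the pattern produced by ring expansion of a 4-alkenyl-4-methoxy-3-alkylcyclobut-2-enone (C4–OMe becomes C5–OMe, the ketene C=O becomes C8–OH). The C4a=C8a bond serves as the alkenyl 2π unit while C1/C4 are ketals, so the tautomer is fixed without an oxidant or a selective (de)methylation.
- Stereochemistry: C1′ (R) is set by (−)-sparteine-mediated enantioselective α-deprotonation of the homoprenyl carbamate and C–C bond formation with retention. The racemic quaternary carbon of the cyclobutenone becomes sp2 in the key step, so its diastereomers converge.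

Key step: step 6

Remark: the sparteine-complexed α-carbamoyloxy organolithium is assumed to be configurationally stable at −78 °C and to add to the ketone with retention, as is general for this class; this gives the (R) descriptor at C1′.

**Step 1**
Reactants: 1 2-bromo-1,4-dimethoxybenzene
Product: 2 1-bromo-3,3,6,6-tetramethoxycyclohexa-1,4-diene
Conditions: Pt anode, constant current, 1% KOH/MeOH, 0 °C, undivided cell
Reagents that add atoms: methanol, CO
Why: Anodic two-electron oxidation of the 1,4-dimethoxyarene in basic methanol (anodic methoxylation) traps the cation twice with methoxide to give the quinone bis(dimethyl ketal), leaving the C–Br bond intact.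

**Step 2**
Reactants: 3 3,4-diisopropoxycyclobut-3-ene-1,2-dione
Product: 5 3-isopropoxycyclobut-3-ene-1,2-dione, via hydride adduct 4 (not isolated)
Conditions: LiAlH(Ot-Bu)3, THF, −78 → −20 °C; then 6 M HCl, CH2Cl2, 0 °C
Reagents that add atoms: water, O
Why: Mono-1,2-reduction of one squarate carbonyl followed by acid ionization of the carbinol to an alkoxy-stabilized allyl cation and hydrolysis (vinylogous hemiketal transposition) should give the semisquarate with loss of isopropanol.

**Step 3**
Reactants: 2 1-bromo-3,3,6,6-tetramethoxycyclohexa-1,4-diene; 5 3-isopropoxycyclobut-3-ene-1,2-dione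
Product: 8 4-methoxy-3-isopropoxy-4-(3,3,6,6-tetramethoxycyclohexa-1,4-dien-1-yl)cyclobut-2-en-1-one, via vinyllithium 6 (not isolated), via lithium alkoxide 7 (not isolated)
Conditions: n-BuLi, THF, −78 °C; cannulate into 5, −78 °C; then MeOTf, −78 → 0 °C
Reagents that add atoms: methyl trifluoromethanesulfonate, COS(=O)(=O)C(F)(F)F
Why: Bromine–lithium exchange gives a vinyllithium that should add 1,2 to the C2 carbonyl (C1 is a deactivated vinylogous ester), and the tertiary lithium alkoxide is O-methylated in situ; this makes the future C5–C4a bond and the C5–OMe group.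

**Step 4**
Reactants: 9 4-methylpent-3-en-1-ol
Product: 10 4-methylpent-3-en-1-yl N,N-diisopropylcarbamate
Conditions: i-Pr2NCOCl, Et3N, toluene, reflux
Reagents that add atoms: N,N-diisopropylcarbamoyl chloride, CC(C)N(C(C)C)C(Cl)=O
Why: Carbamoylation of the primary alcohol (acyl substitution) installs the directing, dipole-stabilizing group needed for α-lithiation.

**Step 5**
Reactants: 10 4-methylpent-3-en-1-yl N,N-diisopropylcarbamate; 8 4-methoxy-3-isopropoxy-4-(3,3,6,6-tetramethoxycyclohexa-1,4-dien-1-yl)cyclobut-2-en-1-one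
Product: 13 (1R)-1-[4-methoxy-3-oxo-4-(3,3,6,6-tetramethoxycyclohexa-1,4-dien-1-yl)cyclobut-1-en-1-yl]-4-methylpent-3-en-1-yl N,N-diisopropylcarbamate, via lithiated carbamate 11 (not isolated), via lithium alkoxide adduct 12 (not isolated)
Conditions: s-BuLi, (−)-sparteine, Et2O, −78 °C; add 8, −78 °C; then (CF3CO)2O, −78 → 0 °C; aq NaHCO3
Reagents that add atoms: water, O
Why: s-BuLi/(−)-sparteine should remove the pro-S α-proton of the carbamate (Hoppe lithiation) to give a configurationally stable (S)-organolithium that adds to the vinylogous-ester carbonyl of 8 with retention, setting C1′ as R; trifluoroacetylation of the tertiary alkoxide, ionization and hydrolysis then transpose the carbonyl (Stork–Danheiser transposition) under non-acidic conditions that spare the bisketal.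

**Step 6**
Reactants: 13 (1R)-1-[4-methoxy-3-oxo-4-(3,3,6,6-tetramethoxycyclohexa-1,4-dien-1-yl)cyclobut-1-en-1-yl]-4-methylpent-3-en-1-yl N,N-diisopropylcarbamate
Product: 16 (1R)-1-(4-hydroxy-1,5,5,8,8-pentamethoxy-5,8-dihydronaphthalen-2-yl)-4-methylpent-3-en-1-yl N,N-diisopropylcarbamate, via dienylketene 14 (not isolated), via cyclohexadienone 15 (not isolated)
Conditions: toluene (0.02 M, degassed), 110 °C
Reagents that add atoms: none
Why: Heating opens the cyclobutenone by conrotatory 4π electrocyclic cleavage of the C1–C4 bond with the donor OMe rotating outward (torquoselectivity), which places the cyclohexadienyl group cis to the new ketene in 14; 6π electrocyclization of the ketene C=C, the C3=C4 alkene and the ring-B C=C then forms the C8–C8a bond to give dienone 15, and enolization aromatizes ring A. The closest known reaction type is the Moore rearrangement of 4-alkenyl-4-alkoxycyclobutenones to hydroquinone mono-ethers. Ring A is closed by 6π electrocyclization (C8–C8a), its other ring bond C5–C4a having been made in step 3. No stereocentre is formed; the racemic quaternary carbon becomes the sp2 C5, so both diastereomers of 13 converge on one product, and the side-chain centre takes no part and is carried through unchanged. The selectivity needed is regiochemical and is fixed by connectivity alone: the C4–OMe carbon becomes C5–OMe beside the C6 side chain and the ketene carbonyl becomes the free C8–OH beside C7–H. Because ring B is kept as the bisketal, the phenol emerges next to a latent quinone and no oxidant or selective demethylation is needed later.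

**Step 7**
Reactants: 16 (1R)-1-(4-hydroxy-1,5,5,8,8-pentamethoxy-5,8-dihydronaphthalen-2-yl)-4-methylpent-3-en-1-yl N,N-diisopropylcarbamate
Product: 17 3-[(1R)-1-hydroxy-4-methylpent-3-en-1-yl]-4,5,5,8,8-pentamethoxy-5,8-dihydronaphthalen-1-ol
Conditions: LiAlH4, THF, reflux; Rochelle salt work-up
Reagents that add atoms: none
Why: Hydride attack at the carbamate carbonyl (reductive decarbamoylation) should release the secondary alkoxide without breaking the C–O bond of the stereocentre; ketals, the alkenes and the phenoxide are inert to LiAlH4.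

**Step 8**
Reactants: 17 3-[(1R)-1-hydroxy-4-methylpent-3-en-1-yl]-4,5,5,8,8-pentamethoxy-5,8-dihydronaphthalen-1-ol
Product: 18 8-hydroxy-6-[(1R)-1-hydroxy-4-methylpent-3-en-1-yl]-5-methoxynaphthalene-1,4-dione
Conditions: 1 M aq HCl, THF, 0 °C → rt
Reagents that add atoms: water, O
Why: Acid hydrolysis of the two benzylic/allylic dimethyl ketals should unveil the C1/C4 quinone carbonyls directly without a redox step, and the C5 methyl ether holds the quinone in the single required tautomer.

**Step 9**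
Reactants: 18 8-hydroxy-6-[(1R)-1-hydroxy-4-methylpent-3-en-1-yl]-5-methoxynaphthalene-1,4-dione; 19 3-methylbut-2-enoic acid
Product: 20 (1R)-1-(4-hydroxy-1-methoxy-5,8-dioxo-5,8-dihydronaphthalen-2-yl)-4-methylpent-3-en-1-yl 3-methylbut-2-enoate
Conditions: DCC, DMAP (cat.), CH2Cl2, 0 °C → rt
Reagents that add atoms: none
Why: Steglich esterification should acylate the secondary side-chain alcohol selectively, because the C8 phenol is deactivated by its strong hydrogen bond to the C1 carbonyl; the C1′–O bond is retained, so the configuration is unchanged.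

**Compound list**

1 | 2-bromo-1,4-dimethoxybenzene | COc1ccc(OC)c(Br)c1 | starting material
2 | 1-bromo-3,3,6,6-tetramethoxycyclohexa-1,4-diene | COC1(OC)C=CC(OC)(OC)C(Br)=C1 | intermediate
3 | 3,4-diisopropoxycyclobut-3-ene-1,2-dione (diisopropyl squarate) | CC(C)OC1=C(OC(C)C)C(=O)C1=O | starting material
4 | 4-hydroxy-2,3-diisopropoxycyclobut-2-en-1-one (racemic) | CC(C)OC1=C(OC(C)C)C(O)C1=O | intermediate
5 | 3-isopropoxycyclobut-3-ene-1,2-dione | CC(C)OC1=CC(=O)C1=O | intermediate
6 | (3,3,6,6-tetramethoxycyclohexa-1,4-dien-1-yl)lithium | [Li]C1=CC(OC)(OC)C=CC1(OC)OC | intermediate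
7 | lithium 2-isopropoxy-4-oxo-1-(3,3,6,6-tetramethoxycyclohexa-1,4-dien-1-yl)cyclobut-2-en-1-olate (racemic) | [Li]OC1(C2=CC(OC)(OC)C=CC2(OC)OC)C(OC(C)C)=CC1=O | intermediate
8 | 4-methoxy-3-isopropoxy-4-(3,3,6,6-tetramethoxycyclohexa-1,4-dien-1-yl)cyclobut-2-en-1-one (racemic) | COC1(C2=CC(OC)(OC)C=CC2(OC)OC)C(OC(C)C)=CC1=O | intermediate
9 | 4-methylpent-3-en-1-ol | CC(C)=CCCO | starting material
10 | 4-methylpent-3-en-1-yl N,N-diisopropylcarbamate | CC(C)=CCCOC(=O)N(C(C)C)C(C)C | intermediate
11 | [(1S)-1-(N,N-diisopropylcarbamoyloxy)-4-methylpent-3-en-1-yl]lithium (sparteine complex) | [Li][C@@H](CC=C(C)C)OC(=O)N(C(C)C)C(C)C | intermediate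
12 | lithium alkoxide of (1R)-1-[1-hydroxy-3-isopropoxy-4-methoxy-4-(3,3,6,6-tetramethoxycyclohexa-1,4-dien-1-yl)cyclobut-2-en-1-yl]-4-methylpent-3-en-1-yl N,N-diisopropylcarbamate (ring diastereomers) | COC1(C2=CC(OC)(OC)C=CC2(OC)OC)C(OC(C)C)=CC1(O[Li])[C@@H](CC=C(C)C)OC(=O)N(C(C)C)C(C)C | intermediate
13 | (1R)-1-[4-methoxy-3-oxo-4-(3,3,6,6-tetramethoxycyclohexa-1,4-dien-1-yl)cyclobut-1-en-1-yl]-4-methylpent-3-en-1-yl N,N-diisopropylcarbamate (both epimers at ring C4) | COC1(C2=CC(OC)(OC)C=CC2(OC)OC)C(=O)C=C1[C@@H](CC=C(C)C)OC(=O)N(C(C)C)C(C)C | intermediate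
14 | dienylketene: 4-methoxy-3-[(1R)-1-(N,N-diisopropylcarbamoyloxy)-4-methylpent-3-en-1-yl]-4-(3,3,6,6-tetramethoxycyclohexa-1,4-dien-1-yl)buta-1,3-dien-1-one, dienyl group cis to the ketene | O=C=C/C([C@@H](CC=C(C)C)OC(=O)N(C(C)C)C(C)C)=C(/OC)C1=CC(OC)(OC)C=CC1(OC)OC | intermediate
15 | (1R)-1-(1,5,5,8,8-pentamethoxy-4-oxo-4,4a,5,8-tetrahydronaphthalen-2-yl)-4-methylpent-3-en-1-yl N,N-diisopropylcarbamate | O=C1C=C([C@@H](CC=C(C)C)OC(=O)N(C(C)C)C(C)C)C(OC)=C2C1C(OC)(OC)C=CC2(OC)OC | intermediate
16 | (1R)-1-(4-hydroxy-1,5,5,8,8-pentamethoxy-5,8-dihydronaphthalen-2-yl)-4-methylpent-3-en-1-yl N,N-diisopropylcarbamate | Oc1cc([C@@H](CC=C(C)C)OC(=O)N(C(C)C)C(C)C)c(OC)c2c1C(OC)(OC)C=CC2(OC)OC | intermediate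
17 | 3-[(1R)-1-hydroxy-4-methylpent-3-en-1-yl]-4,5,5,8,8-pentamethoxy-5,8-dihydronaphthalen-1-ol | Oc1cc([C@@H](CC=C(C)C)O)c(OC)c2c1C(OC)(OC)C=CC2(OC)OC | intermediate
18 | 8-hydroxy-6-[(1R)-1-hydroxy-4-methylpent-3-en-1-yl]-5-methoxynaphthalene-1,4-dione | COc1c([C@@H](CC=C(C)C)O)cc(O)c2c1C(=O)C=CC2=O | intermediate
19 | 3-methylbut-2-enoic acid | CC(C)=CC(=O)O | starting material
20 | (1R)-1-(4-hydroxy-1-methoxy-5,8-dioxo-5,8-dihydronaphthalen-2-yl)-4-methylpent-3-en-1-yl 3-methylbut-2-enoate | COc1c([C@@H](CC=C(C)C)OC(=O)C=C(C)C)cc(O)c2c1C(=O)C=CC2=O | target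

**Step count and risks**

Total steps: 9. Longest linear sequence: 7 steps (from 3 through steps 2, 3, 5, 6, 7, 8, 9; the same length from 1 through step 1).

Most likely to fail, in order:

1. Step 5. The risks are competing deprotonation at the allylic CH2 instead of the α-oxy position, erosion of configuration of the organolithium before it is trapped, slow addition of the bulky sparteine complex to the hindered carbonyl, and carbamoyl migration onto the neighbouring tertiary alkoxide. The fallback takes the stereocentre from a catalyst-controlled ketone reduction instead. It sets out from 8. 1,3-Dithiane is lithiated and alkylated with prenyl bromide to give 2-(3-methylbut-2-en-1-yl)-1,3-dithiane F1. Its 2-lithio derivative (n-BuLi, THF, −30 °C) is added 1,2 to 8 and the adduct is transposed with trifluoroacetic anhydride as in step 5 to give 4-methoxy-3-[2-(3-methylbut-2-en-1-yl)-1,3-dithian-2-yl]-4-(3,3,6,6-tetramethoxycyclohexa-1,4-dien-1-yl)cyclobut-2-en-1-one F2. Thermolysis in toluene at 110 °C should give 4,5,5,8,8-pentamethoxy-3-[2-(3-methylbut-2-en-1-yl)-1,3-dithian-2-yl]-5,8-dihydronaphthalen-1-ol F3. Neutral dethioketalization (MeI, CaCO3, aqueous MeCN) would give 1-(4-hydroxy-1,5,5,8,8-pentamethoxy-5,8-dihydronaphthalen-2-yl)-4-methylpent-3-en-1-one F4. Corey–Bakshi–Shibata reduction with the (S)-oxazaborolidine and BH3·SMe2 (aryl as the large group) should give the (R)-carbinol, which is 17, where the route is rejoined.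

2. Step 6. The risks are loss of methanol from the ketal-bearing ring at 110 °C and disfavoured inward rotation of the ketal-flanked dienyl group, so that the ketene decomposes before it cyclizes. The fallback uses the aryl version of the ring expansion with ring B as a protected hydroquinone. It sets out from 5. Bromohydroquinone is silylated (TIPSCl, imidazole) to 2-bromo-1,4-bis(triisopropylsilyloxy)benzene F5. Bromine–lithium exchange (n-BuLi, THF, −78 °C, where the bulky silyl group suppresses O→C silyl migration), addition to 5 and methylation with MeOTf give 4-[2,5-bis(triisopropylsilyloxy)phenyl]-4-methoxy-3-isopropoxycyclobut-2-en-1-one F6. Addition of 11 and transposition as in step 5 give (1R)-1-{4-[2,5-bis(triisopropylsilyloxy)phenyl]-4-methoxy-3-oxocyclobut-1-en-1-yl}-4-methylpent-3-en-1-yl N,N-diisopropylcarbamate F7. Thermolysis in xylene at 140 °C should give (1R)-1-[4-hydroxy-1-methoxy-5,8-bis(triisopropylsilyloxy)naphthalen-2-yl]-4-methylpent-3-en-1-yl N,N-diisopropylcarbamate F8. LiAlH4 gives 3-[(1R)-1-hydroxy-4-methylpent-3-en-1-yl]-4-methoxy-5,8-bis(triisopropylsilyloxy)naphthalen-1-ol F9. TBAF in THF at 0 °C frees 6-[(1R)-1-hydroxy-4-methylpent-3-en-1-yl]-5-methoxynaphthalene-1,4,8-triol F10, whose 1,4-dihydroxy ring is oxidized by air (or Ag2O) far more easily than the methoxyphenol ring, to give 18, where the route is rejoined.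

3. Step 8. The risk is acid-promoted ionization of the free benzylic alcohol (elimination to the diene or cyclization onto the prenyl alkene) competing with ketal hydrolysis. The fallback carries the side-chain oxygen through the acid step as its final ester. It sets out from 17. Both hydroxyls are acylated with excess 19 (DCC, DMAP) to give (1R)-1-[1,5,5,8,8-pentamethoxy-4-(3-methylbut-2-enoyloxy)-5,8-dihydronaphthalen-2-yl]-4-methylpent-3-en-1-yl 3-methylbut-2-enoate F11. Ketal hydrolysis as in step 8 gives (1R)-1-[1-methoxy-4-(3-methylbut-2-enoyloxy)-5,8-dioxo-5,8-dihydronaphthalen-2-yl]-4-methylpent-3-en-1-yl 3-methylbut-2-enoate F12. The activated aryl ester peri to the quinone carbonyl is then cleaved selectively (K2CO3 cat., MeOH, 0 °C) to give 20 directly.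

**Further compounds**

F1 | step 5 | 2-(3-methylbut-2-en-1-yl)-1,3-dithiane | CC(C)=CCC1SCCCS1
F2 | step 5 | 4-methoxy-3-[2-(3-methylbut-2-en-1-yl)-1,3-dithian-2-yl]-4-(3,3,6,6-tetramethoxycyclohexa-1,4-dien-1-yl)cyclobut-2-en-1-one | COC1(C2=CC(OC)(OC)C=CC2(OC)OC)C(=O)C=C1C3(CC=C(C)C)SCCCS3
F3 | step 5 | 4,5,5,8,8-pentamethoxy-3-[2-(3-methylbut-2-en-1-yl)-1,3-dithian-2-yl]-5,8-dihydronaphthalen-1-ol | Oc1cc(C3(CC=C(C)C)SCCCS3)c(OC)c2c1C(OC)(OC)C=CC2(OC)OC
F4 | step 5 | 1-(4-hydroxy-1,5,5,8,8-pentamethoxy-5,8-dihydronaphthalen-2-yl)-4-methylpent-3-en-1-one | Oc1cc(C(=O)CC=C(C)C)c(OC)c2c1C(OC)(OC)C=CC2(OC)OC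
F5 | step 6 | 2-bromo-1,4-bis(triisopropylsilyloxy)benzene | CC(C)[Si](C(C)C)(C(C)C)Oc1ccc(O[Si](C(C)C)(C(C)C)C(C)C)c(Br)c1
F6 | step 6 | 4-[2,5-bis(triisopropylsilyloxy)phenyl]-4-methoxy-3-isopropoxycyclobut-2-en-1-one | COC1(c2cc(O[Si](C(C)C)(C(C)C)C(C)C)ccc2O[Si](C(C)C)(C(C)C)C(C)C)C(OC(C)C)=CC1=O
F7 | step 6 | (1R)-1-{4-[2,5-bis(triisopropylsilyloxy)phenyl]-4-methoxy-3-oxocyclobut-1-en-1-yl}-4-methylpent-3-en-1-yl N,N-diisopropylcarbamate | COC1(c2cc(O[Si](C(C)C)(C(C)C)C(C)C)ccc2O[Si](C(C)C)(C(C)C)C(C)C)C(=O)C=C1[C@@H](CC=C(C)C)OC(=O)N(C(C)C)C(C)C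
F8 | step 6 | (1R)-1-[4-hydroxy-1-methoxy-5,8-bis(triisopropylsilyloxy)naphthalen-2-yl]-4-methylpent-3-en-1-yl N,N-diisopropylcarbamate | Oc1cc([C@@H](CC=C(C)C)OC(=O)N(C(C)C)C(C)C)c(OC)c2c(O[Si](C(C)C)(C(C)C)C(C)C)ccc(O[Si](C(C)C)(C(C)C)C(C)C)c12
F9 | step 6 | 3-[(1R)-1-hydroxy-4-methylpent-3-en-1-yl]-4-methoxy-5,8-bis(triisopropylsilyloxy)naphthalen-1-ol | Oc1cc([C@@H](CC=C(C)C)O)c(OC)c2c(O[Si](C(C)C)(C(C)C)C(C)C)ccc(O[Si](C(C)C)(C(C)C)C(C)C)c12
F10 | step 6 | 6-[(1R)-1-hydroxy-4-methylpent-3-en-1-yl]-5-methoxynaphthalene-1,4,8-triol | Oc1cc([C@@H](CC=C(C)C)O)c(OC)c2c(O)ccc(O)c12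
F11 | step 8 | (1R)-1-[1,5,5,8,8-pentamethoxy-4-(3-methylbut-2-enoyloxy)-5,8-dihydronaphthalen-2-yl]-4-methylpent-3-en-1-yl 3-methylbut-2-enoate | CC(C)=CC(=O)Oc1cc([C@@H](CC=C(C)C)OC(=O)C=C(C)C)c(OC)c2c1C(OC)(OC)C=CC2(OC)OC
F12 | step 8 | (1R)-1-[1-methoxy-4-(3-methylbut-2-enoyloxy)-5,8-dioxo-5,8-dihydronaphthalen-2-yl]-4-methylpent-3-en-1-yl 3-methylbut-2-enoate | COc1c([C@@H](CC=C(C)C)OC(=O)C=C(C)C)cc(OC(=O)C=C(C)C)c2c1C(=O)C=CC2=O
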